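The route rests on disconnecting the bromocyclohexane ring between its gem-dimethyl carbon C3 and the adjacent methylene C2. That bond is made by a bromonium-initiated cation–olefin cyclization, which exploits the C4(Br)–C3(CH3)2 pair of the ring (a prenyl bromonium ion opened at its tertiary carbon) and the trans C1/C4 pattern: a chair transition state relays the preset C1–H stereocentre to C4–Br, so ring, quaternary carbon and C–Br centre arise in one operation. The precursor is an acyclic citronellal-type enol acetate whose stereogenic carbon already carries the complete bromo-oxabicycle, made from an enantioselective Diels–Alder adduct by bromoetherification; the formyl carbon left by the enol acetate is then excised.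

Key step: step 11

Assumption: 2-bromoacrolein is bought (otherwise one step from acrolein), and in steps 1 and 9 the catalyst antipode named is the one expected from the usual facial models; if the sense proved opposite, the mirror-image catalyst would be used.

Abbreviation: Obc = (1S,3R,4R)-3-bromo-4-methyl-7-oxabicyclo[2.2.1]heptan-1-yl (bromine endo, i.e. anti to the oxygen bridge).

Step 1
Reactants: 1 isoprene (2-methylbuta-1,3-diene); 2 2-bromoacrolein (2-bromoprop-2-enal)
Product: 3 (R)-1-bromo-4-methylcyclohex-3-ene-1-carbaldehyde
Conditions: (S)-2-butyl-4-(1H-indol-3-ylmethyl)-3-tosyl-1,3,2-oxazaborolidin-5-one (10 mol%), CH2Cl2, −78 °C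
Reagents that add atoms: none
Why: Oxazaborolidine-catalysed enantioselective Diels–Alder reaction of a 2-haloacrolein, in which the 2-methyl group of the diene directs the "para" orientation and the catalyst shields one face of the bound s-cis dienophile, so the quaternary centre should form as (R).

Step 2
Reactants: 3 (R)-1-bromo-4-methylcyclohex-3-ene-1-carbaldehyde
Product: 5 (S)-1-(dimethoxymethyl)-4-methylcyclohex-3-en-1-ol, via spiro epoxy ether 4 (not isolated)
Conditions: NaOMe, MeOH, 0 °C; then TsOH·H2O (5 mol%), MeOH, rt
Reagents that add atoms: sodium methoxide, [Na+].[O-]C; methanol, CO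
Why: Epoxy-ether route from an α-halo aldehyde to an α-hydroxy acetal (methoxide adds to the formyl group, the alkoxide displaces the tertiary bromide by intramolecular SN2 with inversion, and acid methanolysis opens the epoxy ether at the acetal carbon), so the tertiary C–O centre should form stereospecifically as (S).

Step 3
Reactants: 5 (S)-1-(dimethoxymethyl)-4-methylcyclohex-3-en-1-ol
Product: 6 (1S,3R,4R)-3-bromo-1-(dimethoxymethyl)-4-methyl-7-oxabicyclo[2.2.1]heptane
Conditions: NBS, CH2Cl2, 0 °C, dark
Reagents that add atoms: N-bromosuccinimide, O=C1CCC(=O)N1Br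
Why: Bromoetherification, in which the tertiary hydroxyl captures the bromonium ion transannularly at the methyl-bearing carbon (Markovnikov, anti), closing the 7-oxabicyclo[2.2.1]heptane with bromine endo; both new centres follow from the carbinol centre because the oxygen can bridge on one face only.

Step 4
Reactants: 6 (1S,3R,4R)-3-bromo-1-(dimethoxymethyl)-4-methyl-7-oxabicyclo[2.2.1]heptane
Product: 7 (1S,3R,4R)-3-bromo-4-methyl-7-oxabicyclo[2.2.1]heptane-1-carbaldehyde
Conditions: CF3CO2H/H2O (9:1), CH2Cl2, 0 °C
Reagents that add atoms: water, O
Why: Acid-catalysed acetal hydrolysis, giving a bridgehead aldehyde that has no α-hydrogen and therefore cannot enolize or epimerize.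

Step 5
Reactants: 7 (1S,3R,4R)-3-bromo-4-methyl-7-oxabicyclo[2.2.1]heptane-1-carbaldehyde; 8 5-bromo-2-methylpent-2-ene
Product: 10 1-(Obc)-5-methylhex-4-en-1-ol (both carbinol epimers), via (4-methylpent-3-en-1-yl)magnesium bromide 9 (not isolated)
Conditions: 8, Mg, THF, rt; then 7, THF, −78 °C; H2O
Reagents that add atoms: none
Why: Grignard addition to a non-enolizable aldehyde; the new carbinol centre is erased in step 6 and the hindered secondary bromide should not react with the Grignard reagent at −78 °C.

Step 6
Reactants: 10 1-(Obc)-5-methylhex-4-en-1-ol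
Product: 11 1-(Obc)-5-methylhex-4-en-1-one
Conditions: Dess–Martin periodinane, NaHCO3, CH2Cl2, rt
Reagents that add atoms: none
Why: Dess–Martin oxidation of the secondary alcohol to the ketone under neutral conditions that leave the alkene, the ether and the bromide untouched.

Step 7
Reactants: 11 1-(Obc)-5-methylhex-4-en-1-one; 12 vinylmagnesium bromide
Product: 13 3-(Obc)-7-methylocta-1,6-dien-3-ol (both carbinol epimers)
Conditions: CeCl3, THF, −78 °C; H2O
Reagents that add atoms: none
Why: Organocerium 1,2-addition to a hindered, enolizable ketone; the configuration of the new carbinol carbon is irrelevant because step 8 makes it trigonal.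

Step 8
Reactants: 13 3-(Obc)-7-methylocta-1,6-dien-3-ol
Product: 14 3-(Obc)-7-methylocta-2,6-dienal (E/Z mixture)
Conditions: pyridinium chlorochromate [C5H5NH][CrO3Cl], CH2Cl2, rt
Reagents that add atoms: pyridinium chlorochromate, [O-][Cr](=O)(=O)Cl.c1cc[nH+]cc1
Why: Babler–Dauben oxidative 1,3-transposition (chromate ester, [3,3] shift, oxidation), the reaction that turns linalool into citral, applied to the same tertiary vinyl carbinol pattern; the alkene geometry need not be controlled.

Step 9
Reactants: 14 3-(Obc)-7-methylocta-2,6-dienal
Product: 15 (3S)-3-(Obc)-7-methyloct-6-enal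
Conditions: (R)-2-tert-butyl-3-methylimidazolidin-4-one·CCl3CO2H (20 mol%), diethyl 2,6-dimethyl-1,4-dihydropyridine-3,5-dicarboxylate (1.2 equiv), CHCl3, −30 °C
Reagents that add atoms: none
Why: Iminium-catalysed transfer hydrogenation of a β,β-disubstituted enal with a Hantzsch ester, in which the E and Z iminium ions interconvert, the one with the bulky bicyclic group trans reacts, and the catalyst exposes one face to hydride, so the C3 centre should be set as (S) while the remote alkene is untouched.

Step 10
Reactants: 15 (3S)-3-(Obc)-7-methyloct-6-enal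
Product: 16 (3S)-3-(Obc)-7-methylocta-1,6-dien-1-yl acetate (E/Z mixture)
Conditions: Ac2O, KOAc, Et3N, 120 °C
Reagents that add atoms: acetic anhydride, CC(=O)OC(C)=O
Why: Enol acetylation of an aldehyde with an α-methylene group (the conditions used for citronellal enol acetate); the stereocentre is β to the carbonyl and is not affected.

Step 11
Reactants: 16 (3S)-3-(Obc)-7-methylocta-1,6-dien-1-yl acetate
Product: 17 (3S,6S)-3-bromo-2,2-dimethyl-6-(Obc)cyclohexane-1-carbaldehyde (both C1 epimers)
Conditions: Et2SBr·SbCl5Br (bromodiethylsulfonium bromopentachloroantimonate, 1.05 equiv), MeNO2, −25 °C; then aq. NaHCO3/Na2SO3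
Reagents that add atoms: bromodiethylsulfonium bromopentachloroantimonate, CC[S+](Br)CC.Br[Sb-](Cl)(Cl)(Cl)(Cl)Cl
Why: The reagent transfers Br+ to the trisubstituted alkene, the more nucleophilic of the two π-systems, and the bromonium ion is opened at its tertiary carbon by the β-carbon of the enol acetate, after which the acetoxycarbenium ion loses its acetyl group on work-up to leave the aldehyde. The closest known reaction type is the bromonium-induced cation–olefin (polyene) cyclization with this sulfonium reagent, here terminated by an enol ester instead of a simple alkene or arene. The cyclohexane closes through a chair by 6-endo opening of the bromonium ion (exo with respect to the enol double bond), whereas 5-exo attack at the secondary carbon would be anti-Markovnikov and should not compete. The new C–Br centre is controlled by the existing C–H centre: anti opening places bromine equatorial, and the bicyclic substituent must also be equatorial because an axial one would be 1,3-diaxial to a methyl group of the forming quaternary carbon, so only the trans (3S,6S) ring should result, and the formyl-bearing carbon forms as a mixture that step 12 erases. The step needs chemoselective bromonium formation, secured by the lower nucleophilicity of the enol acetate and by one equivalent of reagent, and it needs the matched bromonium diastereomer to react, which is secured if Br+ transfer between alkene and diethyl sulfide is reversible, since only the matched ion can reach the all-equatorial chair.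

Step 12
Reactants: 17 (3S,6S)-3-bromo-2,2-dimethyl-6-(Obc)cyclohexane-1-carbaldehyde
Product: 18 (1R,2R,4S)-2-bromo-4-[(1S,4S)-4-bromo-3,3-dimethylcyclohexyl]-1-methyl-7-oxabicyclo[2.2.1]heptane
Conditions: RhCl(PPh3)3 (1.1 equiv), PhCN, 130 °C
Reagents that add atoms: none
Why: Tsuji–Wilkinson decarbonylation (oxidative addition of the formyl C–H bond to monovalent rhodium, CO extrusion, C–H reductive elimination) turns the CH–CHO carbon into the ring CH2, so both epimers converge and no stereocentre of the target is affected.

Compound list
1 | isoprene | C=CC(C)=C | starting material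
2 | 2-bromoacrolein | C=C(Br)C=O | starting material
3 | (R)-1-bromo-4-methylcyclohex-3-ene-1-carbaldehyde | O=C[C@]1(Br)CC=C(C)CC1 | intermediate
4 | (3S)-2-methoxy-6-methyl-1-oxaspiro[2.5]oct-5-ene (both C2 epimers) | COC1O[C@@]12CC=C(C)CC2 | intermediate (not isolated)
5 | (S)-1-(dimethoxymethyl)-4-methylcyclohex-3-en-1-ol | COC(OC)[C@@]1(O)CC=C(C)CC1 | intermediate
6 | (1S,3R,4R)-3-bromo-1-(dimethoxymethyl)-4-methyl-7-oxabicyclo[2.2.1]heptane | COC(OC)[C@@]12CC[C@@](C)(O1)[C@H](Br)C2 | intermediate
7 | (1S,3R,4R)-3-bromo-4-methyl-7-oxabicyclo[2.2.1]heptane-1-carbaldehyde | O=C[C@@]12CC[C@@](C)(O1)[C@H](Br)C2 | intermediate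
8 | 5-bromo-2-methylpent-2-ene | CC(C)=CCCBr | starting material
9 | (4-methylpent-3-en-1-yl)magnesium bromide | CC(C)=CCC[Mg]Br | intermediate (not isolated)
10 | 1-(Obc)-5-methylhex-4-en-1-ol (both carbinol epimers) | CC(C)=CCCC(O)[C@@]12CC[C@@](C)(O1)[C@H](Br)C2 | intermediate
11 | 1-(Obc)-5-methylhex-4-en-1-one | CC(C)=CCCC(=O)[C@@]12CC[C@@](C)(O1)[C@H](Br)C2 | intermediate
12 | vinylmagnesium bromide | C=C[Mg]Br | starting material
13 | 3-(Obc)-7-methylocta-1,6-dien-3-ol (both carbinol epimers) | C=CC(O)(CCC=C(C)C)[C@@]12CC[C@@](C)(O1)[C@H](Br)C2 | intermediate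
14 | 3-(Obc)-7-methylocta-2,6-dienal (E/Z mixture) | O=CC=C(CCC=C(C)C)[C@@]12CC[C@@](C)(O1)[C@H](Br)C2 | intermediate
15 | (3S)-3-(Obc)-7-methyloct-6-enal | O=CC[C@@H]([C@@]12CC[C@@](C)(O1)[C@H](Br)C2)CCC=C(C)C | intermediate
16 | (3S)-3-(Obc)-7-methylocta-1,6-dien-1-yl acetate (E/Z mixture) | CC(=O)OC=C[C@@H]([C@@]12CC[C@@](C)(O1)[C@H](Br)C2)CCC=C(C)C | intermediate
17 | (3S,6S)-3-bromo-2,2-dimethyl-6-(Obc)cyclohexane-1-carbaldehyde (both C1 epimers) | CC1(C)C(C=O)[C@@H]([C@@]23CC[C@@](C)(O2)[C@H](Br)C3)CC[C@@H]1Br | intermediate
18 | (1R,2R,4S)-2-bromo-4-[(1S,4S)-4-bromo-3,3-dimethylcyclohexyl]-1-methyl-7-oxabicyclo[2.2.1]heptane | CC1(C)C[C@@H]([C@@]23CC[C@@](C)(O2)[C@H](Br)C3)CC[C@@H]1Br | target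

Total step count: 12. Longest linear sequence: 12 steps (1 to 18).

Steps most likely to fail

Step 11. Br+ may be taken up by the enol acetate in competition with the trisubstituted alkene. Bromonium formation may also be effectively irreversible, so that the mismatched bromonium ion closes through a boat and erodes the trans selectivity. The fallback sets out from 16 and uses mercury instead of bromine as the initiating electrophile: Hg(OTf)2·PhNMe2 in MeNO2 at −20 °C forms the mercurinium ion reversibly and closes the same ring through the same chair. Work-up with aqueous NaBr should give the equatorial organomercuric bromide F1. Brominolysis with Br2, LiBr and pyridine under O2, which replaces mercury by bromine with retention, then returns to 17.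

Step 12. Oxidative addition to the hindered formyl group, flanked by a quaternary and a tertiary carbon, may be slow, and prolonged heating may cause loss of HBr. The fallback sets out from 17 and removes the carbon as CO2 instead of CO. Oxidation with NaClO2, NaH2PO4 and 2-methyl-2-butene in t-BuOH/H2O should give the carboxylic acid F2. Photoredox hydrodecarboxylation (9-mesityl-10-methylacridinium tetrafluoroborate and (PhS)2 as catalysts, i-Pr2NEt, CF3CH2OH, blue light) then leads to 18.

Step 9. Iminium formation from the enal with its tertiary β-substituent may be slow, and the face selection may be lower than with simple β-aryl or β-alkyl enals. The fallback sets out from ketone 11 and sets the same centre by chelation-controlled hydrogenation. Horner–Wadsworth–Emmons olefination with (EtO)2P(O)CH2CO2Et and NaH in THF should give, after removal of the minor Z isomer, the (E)-enoate F3. Reduction with i-Bu2AlH in CH2Cl2 at −78 °C gives the (E)-allylic alcohol F4. Hydrogenation with H2 and Ru(OAc)2[(S)-BINAP] in MeOH should give the saturated alcohol F5, with the sense assigned by analogy with nerol giving (S)-citronellol and the remote alkene untouched. Dess–Martin oxidation returns to 15.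

Further compounds
F1 | step 11 | 3-(bromomercurio)-2,2-dimethyl-6-(Obc)cyclohexane-1-carbaldehyde, HgBr equatorial and trans to Obc (both C1 epimers) | CC1(C)C(C=O)[C@@H]([C@@]23CC[C@@](C)(O2)[C@H](Br)C3)CC[C@@H]1[Hg]Br
F2 | step 12 | (3S,6S)-3-bromo-2,2-dimethyl-6-(Obc)cyclohexane-1-carboxylic acid (both C1 epimers) | CC1(C)C(C(=O)O)[C@@H]([C@@]23CC[C@@](C)(O2)[C@H](Br)C3)CC[C@@H]1Br
F3 | step 9 | ethyl (E)-3-(Obc)-7-methylocta-2,6-dienoate | CCOC(=O)/C=C(\CCC=C(C)C)[C@@]12CC[C@@](C)(O1)[C@H](Br)C2
F4 | step 9 | (E)-3-(Obc)-7-methylocta-2,6-dien-1-ol | OC/C=C(\CCC=C(C)C)[C@@]12CC[C@@](C)(O1)[C@H](Br)C2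
F5 | step 9 | (3S)-3-(Obc)-7-methyloct-6-en-1-ol | OCC[C@@H]([C@@]12CC[C@@](C)(O1)[C@H](Br)C2)CCC=C(C)C
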